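**Plan**

- **Cuts:** C13=C14 (butenolide, metathesis), the C11 acetate, and C11–C12 (allylation of the C11 aldehyde). Then, in one retro-step, C9–C10 (ring B) is cut together with C4–C5, and the C4 end is put back on C10.
- **Enabling feature:** in ring A (C1–C5, C10) the gem-dimethyl carbon C4, the ring-fusion CH C5 and the methyl-bearing quaternary C10 stand in a row. A 1,2-shift of C4 between C10 and C5 therefore interconverts ring A with a 1,2,2-trimethylcyclopentane that carries C5 as an exocyclic carbinyl carbon. Its nine carbons (C1–C5, C10, C18–C20) are those of camphoric acid minus one CO2.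
- **Forward order:** camphoric acid gives the cyclopentyl methyl ketone. The chain is joined at C6–C7, then at C8–C17 and C9–C11. One cascade enlarges the five-membered ring to ring A and closes ring B with the C8=C17 methylene. The side chain is then added at C11 and the butenolide ring is closed last.
- **Stereochemistry:** C10 comes from C1 of (1S,3R)-camphoric acid (inverted in the shift). C5 comes from a CBS reduction (inverted in the shift). C9 comes from the Z-allylsilane in a chair transition state. C11 comes from a ligand-controlled Nozaki–Hiyama–Kishi allylation.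

Key step: step 9

Assumption: atoms carry labdane numbers (ring A = C1–C5/C10, ring B = C5–C10); (1S,3R)-camphoric acid and compounds 7, 10, 11, 20 and 21 are taken as commercial.

**Step 1**
Reactants: 1 (1S,3R)-camphoric acid
Product: 2 (1S,3R)-3-(methoxycarbonyl)-1,2,2-trimethylcyclopentane-1-carboxylic acid
Conditions: MeOH, H2SO4 (cat.), reflux
Reagents that add atoms: methanol CO
Why: Fischer esterification under steric control should esterify only the secondary carboxyl group and leave the tertiary one, next to the CMe2 carbon, free; no stereocentre is touched.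

**Step 2**
Reactants: 2 (1S,3R)-3-(methoxycarbonyl)-1,2,2-trimethylcyclopentane-1-carboxylic acid
Product: 4 methyl (1R,3S)-3-acetyl-2,2,3-trimethylcyclopentane-1-carboxylate, via acid chloride 3 (not isolated)
Conditions: (COCl)2, DMF (cat.), CH2Cl2, rt; evaporate; MeMgBr, Fe(acac)3 (3 mol %), THF, −78 °C
Reagents that add atoms: methylmagnesium bromide C[Mg]Br
Why: Acid chloride formation followed by iron-catalysed acylation of a Grignard reagent should stop at the ketone, because the acyl chloride reacts far faster than the ester or the neopentylic ketone; the methyl group becomes C6.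

**Step 3**
Reactants: 4 methyl (1R,3S)-3-acetyl-2,2,3-trimethylcyclopentane-1-carboxylate
Product: 5 (1R,3S)-3-acetyl-2,2,3-trimethylcyclopentane-1-carboxylic acid
Conditions: LiOH, THF/MeOH/H2O, 50 °C; then 1 M HCl
Reagents that add atoms: lithium hydroxide [Li+].[OH-]
Why: Saponification frees the carboxyl group; any epimerisation next to it is harmless because that centre is erased in step 4.

**Step 4**
Reactants: 5 (1R,3S)-3-acetyl-2,2,3-trimethylcyclopentane-1-carboxylic acid
Product: 6 1-[(1S)-1,2,2-trimethylcyclopentyl]ethan-1-one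
Conditions: 9-mesityl-10-phenylacridinium BF4 (5 mol %), PhSSPh (10 mol %), i-Pr2NEt (20 mol %), CF3CH2OH, 450 nm LED, rt
Reagents that add atoms: none
Why: In this photoredox hydrodecarboxylation the carboxylate is oxidised, loses CO2, and the secondary ring radical takes hydrogen from thiophenol formed in situ; the ketone and the quaternary stereocentre are not involved.

**Step 5**
Reactants: 6 1-[(1S)-1,2,2-trimethylcyclopentyl]ethan-1-one; 7 propargyl bromide
Product: 9 1-[(1S)-1,2,2-trimethylcyclopentyl]pent-4-yn-1-one, via lithium enolate 8 (not isolated)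
Conditions: LDA, THF, −78 °C; then 7, −78 → 0 °C
Reagents that add atoms: none
Why: Enolate alkylation forms C6–C7; the ketone can enolise on the methyl side only and the propargylic bromide is a fast SN2 partner.

**Step 6**
Reactants: 9 1-[(1S)-1,2,2-trimethylcyclopentyl]pent-4-yn-1-one; 10 (trimethylsilyl)methylmagnesium chloride; 11 benzyl chloromethyl ether
Product: 13 (4Z)-6-(benzyloxy)-4-[(trimethylsilyl)methyl]-1-[(1S)-1,2,2-trimethylcyclopentyl]hex-4-en-1-one, via vinylcopper 12 (not isolated)
Conditions: 10, CuBr·SMe2, Et2O/Me2S, −35 °C; 9, −35 → 0 °C; then 11, DMPU, P(OEt)3, −30 °C → rt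
Reagents that add atoms: none
Why: Normant carbocupration adds the silylmethyl group to the internal alkyne carbon and copper to the terminus in a syn fashion, and the vinylcopper is alkylated by the α-chloro ether with retention. CH2SiMe3 (C17) and CH2OBn (C11) therefore end up cis (Z), and the hindered ketone is not attacked by RCu·MgX2.

**Step 7**
Reactants: 13 (4Z)-6-(benzyloxy)-4-[(trimethylsilyl)methyl]-1-[(1S)-1,2,2-trimethylcyclopentyl]hex-4-en-1-one
Product: 14 (1S,4Z)-6-(benzyloxy)-4-[(trimethylsilyl)methyl]-1-[(1S)-1,2,2-trimethylcyclopentyl]hex-4-en-1-ol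
Conditions: (R)-Me-CBS (0.3 equiv), BH3·SMe2, toluene, −20 °C, slow addition of 13; MeOH quench
Reagents that add atoms: none
Why: Corey–Bakshi–Shibata reduction distinguishes the tert-alkyl group from the primary alkyl chain as cleanly as in pinacolone-type ketones, and the (R)-catalyst should give the (S)-carbinol at C5 under reagent control.

**Step 8**
Reactants: 14 (1S,4Z)-6-(benzyloxy)-4-[(trimethylsilyl)methyl]-1-[(1S)-1,2,2-trimethylcyclopentyl]hex-4-en-1-ol
Product: 15 (1S,4Z)-6-(benzyloxy)-4-[(trimethylsilyl)methyl]-1-[(1S)-1,2,2-trimethylcyclopentyl]hex-4-en-1-yl methanesulfonate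
Conditions: MsCl, Et3N, CH2Cl2, −10 °C
Reagents that add atoms: methanesulfonyl chloride CS(=O)(=O)Cl
Why: Mesylation through sulfene reaches even hindered secondary alcohols, keeps the C5 configuration, and the neopentylic mesylate is inert to SN2 and can be handled.

**Step 9**
Reactants: 15 (1S,4Z)-6-(benzyloxy)-4-[(trimethylsilyl)methyl]-1-[(1S)-1,2,2-trimethylcyclopentyl]hex-4-en-1-yl methanesulfonate
Product: 17 O-benzylalbicanol (1S,4aS,8aS)-1-[(benzyloxy)methyl]-5,5,8a-trimethyl-2-methylidenedecahydronaphthalene, via C10 cation 16 (not isolated)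
Conditions: (CF3)2CHOH, 2,6-di-tert-butyl-4-methylpyridine (1.5 equiv), 0 °C → rt
Reagents that add atoms: none
Why: Proposed new method: ionisation of the neopentylic C5–OMs bond in the strongly ionising, non-nucleophilic solvent is assisted by the antiperiplanar C4–C10 σ-bond, so C4 moves from C10 to C5 (Wagner–Meerwein 1,2-alkyl shift), the trimethylcyclopentane becomes six-membered ring A with a tertiary cation at C10 (16), the Z-allylsilane captures this cation through C9, and the β-silyl cation at C8 loses Me3Si+ to leave the C8=C17 methylene. The closest known reaction types are the solvolytic ring enlargement of (1-methylcyclopentyl)carbinyl sulfonates and the allylsilane-terminated cation–olefin cyclisation, and only their coupling in one cascade is new. Ring A arises by one-carbon enlargement (5→6) and ring B closes 6-endo-trig through a chair-like transition state. C5 is set by inversion at the carbinol carbon fixed in step 7, C10 by attack of C9 anti to the departing C4 (inversion of the camphoric acid quaternary centre, which leaves C4 and C9 antiperiplanar across C5–C10 as in a trans-decalin), and C9 by the Z geometry of the alkene, which places C11 trans to C7 and hence equatorial. The step needs migration of C4 rather than of C1 or the methyl group, and this is secured because C4 is the only tert-alkyl migrating group, the C4–C10 bond joins two quaternary carbons and is the weakest and most electron-rich σ-bond at C10, and only a ring bond releases the cyclopentane strain. The hindered pyridine keeps the medium free of strong acid, so neither the allylsilane nor the new exocyclic alkene should be protonated, and silicon fixes the position of the double bond.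

**Step 10**
Reactants: 17 O-benzylalbicanol
Product: 18 albicanol [(1S,4aS,8aS)-5,5,8a-trimethyl-2-methylidenedecahydronaphthalen-1-yl]methanol
Conditions: Li, NH3(l)/THF, −78 °C; NH4Cl
Reagents that add atoms: none
Why: Dissolving-metal cleavage of the benzyl ether leaves the isolated 1,1-disubstituted alkene and all stereocentres untouched.

**Step 11**
Reactants: 18 albicanol
Product: 19 albicanal (1S,4aS,8aS)-5,5,8a-trimethyl-2-methylidenedecahydronaphthalene-1-carbaldehyde
Conditions: Dess–Martin periodinane, NaHCO3, CH2Cl2, 0 °C; used at once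
Reagents that add atoms: none
Why: Buffered Dess–Martin oxidation is mild enough to avoid epimerisation at C9 and migration of the alkene into conjugation.

**Step 12**
Reactants: 20 2-(bromomethyl)acrylic acid; 21 allyl alcohol
Product: 22 prop-2-en-1-yl 2-(bromomethyl)acrylate
Conditions: p-TsOH (cat.), toluene, Dean–Stark, reflux
Reagents that add atoms: none
Why: Acid-catalysed esterification with azeotropic removal of water avoids the nucleophilic catalysts that would displace the allylic bromide.

**Step 13**
Reactants: 19 albicanal; 22 prop-2-en-1-yl 2-(bromomethyl)acrylate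
Product: 24 prop-2-en-1-yl (4R)-4-hydroxy-2-methylidene-4-[(1S,4aS,8aS)-5,5,8a-trimethyl-2-methylidenedecahydronaphthalen-1-yl]butanoate, via trimethylsilyl ether 23 (not isolated)
Conditions: CrCl2 (10 mol %), carbazole-bridged bis(oxazoline) ligand (12 mol %, the enantiomer that directs Re-face attack), Mn, Me3SiCl, i-Pr2NEt (cat.), THF, 0 °C → rt; then 1 M citric acid, THF
Reagents that add atoms: none
Why: The catalytic asymmetric Nozaki–Hiyama–Kishi 2-(alkoxycarbonyl)allylation is neutral enough to preserve C9. The allylchromium(III) adds through a closed chair transition state to the aldehyde face chosen by the ligand (Re, giving 11R), and in-situ silylation of the alkoxide blocks lactonisation onto the allyl ester.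

**Step 14**
Reactants: 24 prop-2-en-1-yl (4R)-4-hydroxy-2-methylidene-4-[(1S,4aS,8aS)-5,5,8a-trimethyl-2-methylidenedecahydronaphthalen-1-yl]butanoate
Product: 25 prop-2-en-1-yl (4R)-4-acetoxy-2-methylidene-4-[(1S,4aS,8aS)-5,5,8a-trimethyl-2-methylidenedecahydronaphthalen-1-yl]butanoate
Conditions: Ac2O, pyridine, DMAP (cat.), CH2Cl2, 0 °C → rt
Reagents that add atoms: acetic anhydride CC(=O)OC(C)=O
Why: DMAP-catalysed acetylation takes place at oxygen with retention at C11 and removes the hydroxyl group that could otherwise lactonise.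

**Step 15**
Reactants: 25 prop-2-en-1-yl (4R)-4-acetoxy-2-methylidene-4-[(1S,4aS,8aS)-5,5,8a-trimethyl-2-methylidenedecahydronaphthalen-1-yl]butanoate
Product: 26 target (1R)-1-[(1S,4aS,8aS)-5,5,8a-trimethyl-2-methylidenedecahydronaphthalen-1-yl]-2-(2-oxo-2,5-dihydrofuran-3-yl)ethyl acetate
Conditions: second-generation Grubbs catalyst (5 mol %), 1,4-benzoquinone (10 mol %), CH2Cl2, reflux
Reagents that add atoms: none
Why: Ring-closing metathesis starts at the allyl ester and closes on the acrylate methylene to give the α-substituted butenolide (C13=C14); the hindered C8=C17 methylene could only form a nine-membered ring and should stay a spectator.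

**Compound list**

1 | (1S,3R)-camphoric acid | C[C@]1(C(=O)O)CC[C@@H](C(=O)O)C1(C)C | starting material
2 | (1S,3R)-3-(methoxycarbonyl)-1,2,2-trimethylcyclopentane-1-carboxylic acid | C[C@]1(C(=O)O)CC[C@@H](C(=O)OC)C1(C)C | intermediate
3 | methyl (1R,3S)-3-(chlorocarbonyl)-2,2,3-trimethylcyclopentane-1-carboxylate | C[C@]1(C(=O)Cl)CC[C@@H](C(=O)OC)C1(C)C | intermediate
4 | methyl (1R,3S)-3-acetyl-2,2,3-trimethylcyclopentane-1-carboxylate | C[C@]1(C(C)=O)CC[C@@H](C(=O)OC)C1(C)C | intermediate
5 | (1R,3S)-3-acetyl-2,2,3-trimethylcyclopentane-1-carboxylic acid | C[C@]1(C(C)=O)CC[C@@H](C(=O)O)C1(C)C | intermediate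
6 | 1-[(1S)-1,2,2-trimethylcyclopentyl]ethan-1-one | C[C@]1(C(C)=O)CCCC1(C)C | intermediate
7 | propargyl bromide | C#CCBr | starting material
8 | lithium enolate of 6 | C=C(O[Li])[C@@]1(C)CCCC1(C)C | intermediate
9 | 1-[(1S)-1,2,2-trimethylcyclopentyl]pent-4-yn-1-one | C#CCCC(=O)[C@@]1(C)CCCC1(C)C | intermediate
10 | (trimethylsilyl)methylmagnesium chloride | C[Si](C)(C)C[Mg]Cl | starting material
11 | benzyl chloromethyl ether | ClCOCc1ccccc1 | starting material
12 | vinylcopper from syn-carbocupration of 9 (Cu cis to CH2SiMe3) | C[Si](C)(C)C/C(CCC(=O)[C@@]1(C)CCCC1(C)C)=C\[Cu] | intermediate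
13 | (4Z)-6-(benzyloxy)-4-[(trimethylsilyl)methyl]-1-[(1S)-1,2,2-trimethylcyclopentyl]hex-4-en-1-one | C[Si](C)(C)C/C(CCC(=O)[C@@]1(C)CCCC1(C)C)=C\COCc1ccccc1 | intermediate
14 | (1S,4Z)-6-(benzyloxy)-4-[(trimethylsilyl)methyl]-1-[(1S)-1,2,2-trimethylcyclopentyl]hex-4-en-1-ol | C[Si](C)(C)C/C(CC[C@H](O)[C@@]1(C)CCCC1(C)C)=C\COCc1ccccc1 | intermediate
15 | methanesulfonate of 14 | C[Si](C)(C)C/C(CC[C@H](OS(C)(=O)=O)[C@@]1(C)CCCC1(C)C)=C\COCc1ccccc1 | intermediate
16 | ring-enlarged tertiary C10 cation (1,3,3-trimethylcyclohexyl cation with the allylsilane chain on C5) | C[C+]1CCCC(C)(C)[C@@H]1CC/C(C[Si](C)(C)C)=C/COCc1ccccc1 | intermediate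
17 | O-benzylalbicanol | C=C1CC[C@H]2C(C)(C)CCC[C@]2(C)[C@H]1COCc1ccccc1 | intermediate
18 | albicanol | C=C1CC[C@H]2C(C)(C)CCC[C@]2(C)[C@H]1CO | intermediate
19 | albicanal | C=C1CC[C@H]2C(C)(C)CCC[C@]2(C)[C@H]1C=O | intermediate
20 | 2-(bromomethyl)acrylic acid | C=C(CBr)C(=O)O | starting material
21 | allyl alcohol | C=CCO | starting material
22 | prop-2-en-1-yl 2-(bromomethyl)acrylate | C=CCOC(=O)C(=C)CBr | intermediate
23 | trimethylsilyl ether of 24 | C=C1CC[C@H]2C(C)(C)CCC[C@]2(C)[C@H]1[C@@H](CC(=C)C(=O)OCC=C)O[Si](C)(C)C | intermediate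
24 | (11R)-hydroxy allyl ester | C=C1CC[C@H]2C(C)(C)CCC[C@]2(C)[C@H]1[C@@H](CC(=C)C(=O)OCC=C)O | intermediate
25 | (11R)-acetoxy allyl ester | C=C1CC[C@H]2C(C)(C)CCC[C@]2(C)[C@H]1[C@@H](CC(=C)C(=O)OCC=C)OC(C)=O | intermediate
26 | CNP0182424.2, (11R)-11-acetoxylabda-8(17),13-dien-16,15-olide | C=C1CC[C@H]2C(C)(C)CCC[C@]2(C)[C@H]1[C@@H](CC1=CCOC1=O)OC(C)=O | target

**Step count**

Total step count: 15. Longest linear sequence: 14 (steps 1–11 and 13–15).

**Steps most likely to fail**

**1. Step 9.**
- What may go wrong: after the shift the C10 cation may lose a proton or take a hydride from C5 faster than ring B closes. The allylsilane may also be protodesilylated in the protic medium.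
- Fallback (sets out from 9, comes back at 17): the two events are separated, and the silane is brought in between them, using known reaction types only.
- CBS reduction of 9 as in step 7 should give (1S)-1-[(1S)-1,2,2-trimethylcyclopentyl]pent-4-yn-1-ol F1.
- MsCl/Et3N should give its methanesulfonate F2.
- Et2AlCl in CH2Cl2 (−78 → 0 °C) should ionise F2 with the same Wagner–Meerwein ring enlargement of a cyclopentylcarbinyl sulfonate, but end it with chloride, giving (2S)-2-(but-3-yn-1-yl)-1-chloro-1,3,3-trimethylcyclohexane F3. The configuration at the chloride carbon is of no consequence.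
- Carbocupration with 10/CuBr·SMe2 and trapping with 11, as in step 6, should turn the alkyne into {(2Z)-4-(benzyloxy)-2-[2-((1S)-2-chloro-2,6,6-trimethylcyclohexyl)ethyl]but-2-en-1-yl}trimethylsilane F4.
- TiCl4 in CH2Cl2 at −78 °C should re-ionise the tertiary chloride for the Lewis-acid-mediated tert-alkylation of an allylsilane, here intramolecular, to give 17.

**2. Step 6.**
- What may go wrong: sluggish or poorly regioselective transfer of the silylmethyl group from copper to the alkyne, or incomplete alkylation of the vinylcopper.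
- Fallback (sets out from 9, comes back at 14): the trisubstituted alkene is built by trans-hydroalumination and cross-coupling instead.
- 9 is first reduced under CBS conditions to the alkynol already described as F1.
- Its dianion (n-BuLi, 2 equiv) with paraformaldehyde should give (6S)-6-[(1S)-1,2,2-trimethylcyclopentyl]hex-2-yne-1,6-diol F5.
- Red-Al and then I2 should give (2Z,6S)-3-iodo-6-[(1S)-1,2,2-trimethylcyclopentyl]hex-2-ene-1,6-diol F6.
- Kumada coupling with 10 and Pd(PPh3)4 should give, with retention, (2Z,6S)-3-[(trimethylsilyl)methyl]-6-[(1S)-1,2,2-trimethylcyclopentyl]hex-2-ene-1,6-diol F7.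
- NaH (1 equiv)/BnBr should benzylate only the primary allylic hydroxyl group to give 14.

**3. Step 13.**
- What may go wrong: poor facial selectivity if the catalyst has to work against the bias of the crowded aldehyde.
- Fallback (sets out from 19, comes back at 24): the C–C bond is made without stereocontrol and C11 is set afterwards by hydride delivery.
- Indium-mediated Barbier allylation of 19 with 22 in THF/H2O should give 24 together with its epimer prop-2-en-1-yl (4S)-4-hydroxy-2-methylidene-4-[(1S,4aS,8aS)-5,5,8a-trimethyl-2-methylidenedecahydronaphthalen-1-yl]butanoate F8.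
- Buffered Dess–Martin oxidation of the mixture should give prop-2-en-1-yl 2-methylidene-4-oxo-4-[(1S,4aS,8aS)-5,5,8a-trimethyl-2-methylidenedecahydronaphthalen-1-yl]butanoate F9.
- CBS reduction with the (S)-catalyst and catecholborane at low temperature reads the decalinyl group as large and the CH2 group as small, and should return 24.

**Further compounds**

F1 | step 9 | (1S)-1-[(1S)-1,2,2-trimethylcyclopentyl]pent-4-yn-1-ol | C#CCC[C@H](O)[C@@]1(C)CCCC1(C)C
F2 | step 9 | (1S)-1-[(1S)-1,2,2-trimethylcyclopentyl]pent-4-yn-1-yl methanesulfonate | C#CCC[C@H](OS(C)(=O)=O)[C@@]1(C)CCCC1(C)C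
F3 | step 9 | (2S)-2-(but-3-yn-1-yl)-1-chloro-1,3,3-trimethylcyclohexane | CC1(Cl)CCCC(C)(C)[C@@H]1CCC#C
F4 | step 9 | {(2Z)-4-(benzyloxy)-2-[2-((1S)-2-chloro-2,6,6-trimethylcyclohexyl)ethyl]but-2-en-1-yl}trimethylsilane | CC1(Cl)CCCC(C)(C)[C@@H]1CC/C(C[Si](C)(C)C)=C/COCc1ccccc1
F5 | step 6 | (6S)-6-[(1S)-1,2,2-trimethylcyclopentyl]hex-2-yne-1,6-diol | OCC#CCC[C@H](O)[C@@]1(C)CCCC1(C)C
F6 | step 6 | (2Z,6S)-3-iodo-6-[(1S)-1,2,2-trimethylcyclopentyl]hex-2-ene-1,6-diol | OC/C=C(\I)CC[C@H](O)[C@@]1(C)CCCC1(C)C
F7 | step 6 | (2Z,6S)-3-[(trimethylsilyl)methyl]-6-[(1S)-1,2,2-trimethylcyclopentyl]hex-2-ene-1,6-diol | OC/C=C(\C[Si](C)(C)C)CC[C@H](O)[C@@]1(C)CCCC1(C)C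
F8 | step 13 | prop-2-en-1-yl (4S)-4-hydroxy-2-methylidene-4-[(1S,4aS,8aS)-5,5,8a-trimethyl-2-methylidenedecahydronaphthalen-1-yl]butanoate | C=C1CC[C@H]2C(C)(C)CCC[C@]2(C)[C@H]1[C@H](CC(=C)C(=O)OCC=C)O
F9 | step 13 | prop-2-en-1-yl 2-methylidene-4-oxo-4-[(1S,4aS,8aS)-5,5,8a-trimethyl-2-methylidenedecahydronaphthalen-1-yl]butanoate | C=C1CC[C@H]2C(C)(C)CCC[C@]2(C)[C@H]1C(=O)CC(=C)C(=O)OCC=C
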